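**Retrosynthetic overview**
1. Feature: in the seven-membered carbocycle (ring C), the CH(2,4-dihydroxyphenyl)–CH2 bond (C10–C11) joins a benzylic carbon on ring B to a benzylic carbon on ring A. It is cut as C10=C11 and traced back to loss of SO2 from an eight-membered bis-benzylic sulfone.
2. Endgame: eight O-methyl groups are removed. Ring E is opened at C2'–C3' (carbene C–H insertion), giving an aryl ketone that comes from an aryl bromide on ring-A carbon d, carried from the first step.
3. C10 comes from acid-catalysed hydroarylation of the ring-C alkene with 1,3-dimethoxybenzene. The alkene comes from the sulfone, and the sulfone from two ArCH2Br arms and sulfide.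
4. The ring-B arm comes from formylation. Ring D comes from an enantioselective carbene C–H insertion followed by C2 epimerisation. The diaryl ketone comes from a symmetric dibromide and an aroyl chloride.
5. Order of ring formation: D, then the eight-membered sulfur ring, then C by contraction, then E.

Key step: step 15

Labels:
- Ring A is the central benzene. Its carbons are a (O of ring D), b (CH), c (O of ring E), d (C3' of ring E), e (C11H2) and f (C3 of ring D).
- Ring B is the dioxygenated arene fused to ring C.
- Ring D is the inner dihydrofuran (O1, C2, C3).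
- Ring E is the outer dihydrofuran (O1', C2', C3').
- C10 is CH(aryl) on ring B, and C11 is CH2 on ring A.

Assumption: Rh2(S-PTAD)4 is taken to deliver the 3S centre of ring D and its mirror image the 3'R centre of ring E. If the sense of induction on these substrates is the reverse, the two catalysts change places and nothing else changes.

**Step 1**
Reactants: 1 3,5-dimethoxybenzyl alcohol
Product: 2 (2,6-dibromo-3,5-dimethoxyphenyl)methanol
Conditions: NBS (2.1 equiv), MeCN, 0 °C → rt
Reagents that add atoms: N-bromosuccinimide, O=C1CCC(=O)N1Br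
Why: Electrophilic aromatic bromination places each bromine para to one methoxy group and ortho to the other, the site between the two methoxy groups reacting last, so the symmetric dibromide should form, one bromine serving step 3 and the other marking carbon d, which no late electrophilic substitution could pick out among the many activated arene positions.

**Step 2**
Reactants: 2 (2,6-dibromo-3,5-dimethoxyphenyl)methanol
Product: 3 [(2,6-dibromo-3,5-dimethoxyphenyl)methoxy]triisopropylsilane
Conditions: TIPSCl, imidazole, DMF, rt
Reagents that add atoms: chlorotriisopropylsilane, CC(C)[Si](Cl)(C(C)C)C(C)C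
Why: Standard silylation of a primary alcohol, the bulky TIPS group being chosen because it resists O-to-C silyl migration in the ortho-lithiated arene, tolerates BCl3, hydrazine, TFA and the Vilsmeier reagent, and leaves its oxygen a poor partner for a carbene.

**Step 3**
Reactants: 3 [(2,6-dibromo-3,5-dimethoxyphenyl)methoxy]triisopropylsilane; 4 3,5-dimethoxybenzoyl chloride
Product: 6 [3-bromo-4,6-dimethoxy-2-(triisopropylsilyloxymethyl)phenyl](3,5-dimethoxyphenyl)methanone, via aryllithium 5 (not isolated)
Conditions: n-BuLi (1.0 equiv), THF, −78 °C; cannulated into 4 (1.5 equiv), THF, −78 °C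
Reagents that add atoms: none
Why: Lithium–bromine exchange on a dibromide whose two bromines are equivalent (the remaining one is meta to lithium, so no aryne can form) is followed by acylation with inverse addition, which should stop at the ketone because the doubly ortho-substituted carbonyl group is shielded from a second bulky aryllithium.

**Step 4**
Reactants: 6 diaryl ketone
Product: 7 [3-bromo-6-hydroxy-4-methoxy-2-(triisopropylsilyloxymethyl)phenyl](3,5-dimethoxyphenyl)methanone
Conditions: BCl3 (1.2 equiv), CH2Cl2, −78 → −10 °C; H2O
Reagents that add atoms: none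
Why: Chelation-controlled aryl methyl ether cleavage, in which BCl3 bridges the ketone oxygen and the only methoxy group ortho to it (carbon a), so chloride removes that methyl group alone and the three other methoxy groups stay.

**Step 5**
Reactants: 7 ortho-hydroxy ketone
Product: 8 hydrazone of 7 (E/Z mixture, of no consequence)
Conditions: N2H4·H2O (20 equiv), AcOH (cat.), EtOH, 85 °C, sealed tube
Reagents that add atoms: hydrazine hydrate, NN.O
Why: Hydrazone condensation is run at the free-phenol stage, where the O–H···O=C hydrogen bond pulls the carbonyl group toward the plane of ring A and uncovers its faces and the O–H···N bond of the product drives the equilibrium, which eases a reaction that is slow for doubly ortho-substituted benzophenones.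

**Step 6**
Reactants: 8 phenol hydrazone; 9 4-methoxybenzyl chloride
Product: 10 hydrazone of [3-bromo-4-methoxy-6-(4-methoxybenzyloxy)-2-(triisopropylsilyloxymethyl)phenyl](3,5-dimethoxyphenyl)methanone
Conditions: 9 (1.05 equiv), K2CO3, DMF, rt, argon
Reagents that add atoms: none
Why: Williamson ether synthesis in which K2CO3 ionises only the phenol, and the phenoxide should outrun the weakly nucleophilic, conjugated hydrazone NH2 for one equivalent of the benzylic chloride.

**Step 7**
Reactants: 10 ether hydrazone
Product: 12 (2R,3S)-5-bromo-3-(3,5-dimethoxyphenyl)-6-methoxy-2-(4-methoxyphenyl)-4-(triisopropylsilyloxymethyl)-2,3-dihydrobenzofuran (cis), via diazo compound 11 (not isolated)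
Conditions: MnO2 (10 equiv), CH2Cl2, 0 °C, filtered under argon; filtrate added to Rh2(S-PTAD)4 (dirhodium tetrakis[(S)-(1-adamantyl)(phthalimido)acetate], 1 mol %), CH2Cl2, 0 °C → rt
Reagents that add atoms: none
Why: MnO2 dehydrogenates the hydrazone to the diaryldiazomethane, whose donor/donor dirhodium carbene undergoes enantioselective intramolecular C–H insertion into the O–CH2Ar group to close the five-membered ring, the chiral carboxylate pocket fixing C3 as S and the hydride-transfer-like transition state placing the two aryl groups cis (C2 R), while insertion at the silyloxymethyl arm would need a four- or seven-membered ring.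

**Step 8**
Reactants: 12 cis-dihydrobenzofuran
Product: 13 (2S,3S)-5-bromo-3-(3,5-dimethoxyphenyl)-6-methoxy-2-(4-methoxyphenyl)-4-(triisopropylsilyloxymethyl)-2,3-dihydrobenzofuran (trans)
Conditions: TFA (5 equiv), CH2Cl2, 0 °C
Reagents that add atoms: none
Why: Acid-mediated epimerisation by reversible ionisation of the C2–O bond to the 4-methoxybenzylic cation and re-closure by the phenol oxygen should funnel the crowded cis isomer into the trans isomer (C2 becomes S), while C3 takes no part and keeps its configuration.

**Step 9**
Reactants: 13 trans-dihydrobenzofuran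
Product: 14 2-[(2S,3S)-5-bromo-6-methoxy-2-(4-methoxyphenyl)-4-(triisopropylsilyloxymethyl)-2,3-dihydrobenzofuran-3-yl]-4,6-dimethoxybenzaldehyde
Conditions: POCl3 (1.5 equiv), DMF, 0 → 50 °C; H2O, 0 °C
Reagents that add atoms: N,N-dimethylformamide, CN(C)C=O; water, O
Why: Vilsmeier–Haack formylation goes to the most nucleophilic free position, para to one and ortho to the other methoxy group of the pendant ring B (its two such sites are equivalent by rotation), whereas ring A offers only the site between two oxygens and is deactivated by bromine.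

**Step 10**
Reactants: 14 aldehyde
Product: 15 {2-[(2S,3S)-5-bromo-6-methoxy-2-(4-methoxyphenyl)-4-(triisopropylsilyloxymethyl)-2,3-dihydrobenzofuran-3-yl]-4,6-dimethoxyphenyl}methanol
Conditions: NaBH4, THF/MeOH, 0 °C
Reagents that add atoms: none
Why: Borohydride reduction of an aryl aldehyde, with nothing else in the molecule reducible under these conditions.

**Step 11**
Reactants: 15 silyl ether alcohol
Product: 16 diol: (2S,3S)-5-bromo-4-(hydroxymethyl)-3-[2-(hydroxymethyl)-3,5-dimethoxyphenyl]-6-methoxy-2-(4-methoxyphenyl)-2,3-dihydrobenzofuran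
Conditions: TBAF, THF, 0 °C → rt
Reagents that add atoms: none
Why: Fluoride-driven desilylation proceeds without acid and so spares the easily ionised 2,4-dimethoxybenzylic alcohol.

**Step 12**
Reactants: 16 diol
Product: 17 (2S,3S)-5-bromo-4-(bromomethyl)-3-[2-(bromomethyl)-3,5-dimethoxyphenyl]-6-methoxy-2-(4-methoxyphenyl)-2,3-dihydrobenzofuran
Conditions: CBr4, PPh3, CH2Cl2, −10 °C; short silica plug, used at once
Reagents that add atoms: carbon tetrabromide, BrC(Br)(Br)Br
Why: The Appel reaction converts both primary benzylic alcohols into bromides under neutral conditions, which matters because the ring-B arm is a labile 2,4-dimethoxybenzylic bromide that has to be kept cold and used directly.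

**Step 13**
Reactants: 17 bis(bromomethyl) compound
Product: 18 eight-membered cyclic sulfide: 17 with the two CH2Br groups joined as a C11H2–S–C10H2 bridge, (2S,3S)-trans ring D, Br on carbon d
Conditions: Na2S (anhydrous, 1.2 equiv), DMF/THF, slow addition of 17 (about 2 mM), 0 °C → rt
Reagents that add atoms: sodium sulfide, [Na+].[Na+].[S-2]
Why: Double SN2 displacement under high dilution in an aprotic medium (so the labile bromide is not solvolysed), in which the thiolate formed first finds the second benzylic bromide held nearby by the C3 hinge, so the ring should close in preference to oligomerisation.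

**Step 14**
Reactants: 18 cyclic sulfide
Product: 19 eight-membered cyclic sulfone (S,S-dioxide of 18), (2S,3S)-trans ring D, Br on carbon d
Conditions: Oxone, THF/MeOH/H2O, 0 °C → rt
Reagents that add atoms: potassium peroxymonosulfate (active part of Oxone), [K+].[O-]S(=O)(=O)OO
Why: Sulfide-to-sulfone oxidation by peroxymonosulfate is much faster than any attack on the methoxyarenes.

**Step 15**
Reactants: 19 cyclic sulfone
Product: 22 bromo dibenzocycloheptene: tetracycle with rings A, B, C and D, C10=C11 double bond, (2S,3S)-trans ring D, Br on carbon d, via alpha-bromo sulfone 20 (not isolated), via episulfone 21 (not isolated)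
Conditions: KOH on Al2O3, CBr2F2, t-BuOH/CH2Cl2, 0 °C → rt
Reagents that add atoms: none
Why: Hydroxide removes a proton next to the sulfone, CBr2F2 transfers bromine to that carbanion to give 20, deprotonation at the other alpha carbon is followed by internal displacement of bromide to give the thiirane 1,1-dioxide 21, and 21 expels SO2 to leave the C10=C11 bond. This is the Ramberg–Bäcklund reaction in its in-situ halogenation form, which is established for cyclic and for dibenzylic sulfones. The three-membered ring closes 3-exo-tet, and the same C–C bond closes ring C, so the eight-membered ring contracts to the seven-membered one. No lasting stereocentre arises, since the two centres of 21 disappear with the SO2 and a seven-membered ring can hold only the Z alkene. The step needs chemoselective deprotonation, which the large acidity gap between the benzylic SO2CH2 groups and the doubly benzylic C3–H of ring D secures, so the trans furan stays intact, and it does not matter which CH2 is brominated first because both paths lead to 22. The aryl bromide and the ethers are inert to KOH at this temperature, and carbon e of ring A, which lies meta to both ring-A oxygens, never has to act as a nucleophile.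

**Step 16**
Reactants: 22 bromo dibenzocycloheptene; 23 1,3-dimethoxybenzene
Product: 24 (2S,3S,10S)-10-(2,4-dimethoxyphenyl)-10,11-dihydro derivative of 22 (aryl group on the face of ring C that carries the C3–H)
Conditions: 23 (5 equiv), TfOH (0.2 equiv), CH2Cl2, −60 → −20 °C
Reagents that add atoms: none
Why: Brønsted-acid-catalysed Friedel–Crafts hydroarylation of an electron-rich styrene, in which protonation at C11 gives the C10 cation stabilised by the ortho and para methoxy groups of ring B (the ring-A oxygens are meta to carbon e and cannot support the other cation), 1,3-dimethoxybenzene attacks through its C4, and because ring A is folded over one face of the planar cation the arene should come from the open convex face, syn to the C3–H, setting C10 as S, while catalytic acid and low temperature keep the C2–O bond of ring D closed.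

**Step 17**
Reactants: 24 aryl bromide; 4 3,5-dimethoxybenzoyl chloride
Product: 26 ketone: 24 with Br on carbon d replaced by a 3,5-dimethoxybenzoyl group, (2S,3S,10S), via aryllithium 25 (not isolated)
Conditions: n-BuLi (1.05 equiv), THF, −78 °C; cannulated into 4 (2 equiv), THF, −78 °C
Reagents that add atoms: none
Why: Lithium–bromine exchange, faster at −78 °C than any deprotonation, followed by acylation as in step 3 places the aroyl group exactly at the position the bromine has marked since step 1.

**Step 18**
Reactants: 26 ketone
Product: 27 ortho-hydroxy ketone: 26 with the methoxy group on carbon c converted to OH, (2S,3S,10S)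
Conditions: BCl3 (1.5 equiv), CH2Cl2, −78 → −20 °C; H2O
Reagents that add atoms: none
Why: Chelation-controlled demethylation as in step 4, since the new ketone has a single ortho methoxy group (carbon c), and a chelating equivalent of BCl3 at low temperature should leave the seven other methyl ethers and the ring-D ether untouched.

**Step 19**
Reactants: 27 ortho-hydroxy ketone
Product: 28 hydrazone of 27 (E/Z mixture), (2S,3S,10S)
Conditions: N2H4·H2O (20 equiv), AcOH (cat.), n-BuOH, 100 °C, sealed tube
Reagents that add atoms: hydrazine hydrate, NN.O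
Why: Phenol-assisted hydrazone condensation as in step 5, on a ketone with the same ortho pattern (OH and a benzylic CH2).

**Step 20**
Reactants: 28 phenol hydrazone; 9 4-methoxybenzyl chloride
Product: 29 4-methoxybenzyl ether of 28 at the oxygen on carbon c, (2S,3S,10S)
Conditions: 9 (1.05 equiv), K2CO3, DMF, rt, argon
Reagents that add atoms: none
Why: Williamson ether synthesis selective for the phenoxide over the hydrazone NH2, as in step 6.

**Step 21**
Reactants: 29 ether hydrazone
Product: 31 octamethyl ether with cis ring E, (2S,3S,10S,2'S,3'R), via diazo compound 30 (not isolated)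
Conditions: MnO2 (10 equiv), CH2Cl2, 0 °C, filtered under argon; filtrate added to Rh2(R-PTAD)4 (1 mol %), CH2Cl2, 0 °C → rt
Reagents that add atoms: none
Why: The same oxidation and enantioselective intramolecular carbene C–H insertion as in step 7 is run with the mirror-image catalyst because ring E needs the opposite local sense (C3' R), catalyst control being expected to override the remote resident centres, with the cis product (C2' S) again the kinetic one.

**Step 22**
Reactants: 31 cis-ring-E compound
Product: 32 octamethyl ether of the target, (2S,3S,10S,2'R,3'R), both dihydrofurans trans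
Conditions: TFA (5 equiv), CH2Cl2, 0 °C
Reagents that add atoms: none
Why: Acid epimerisation as in step 8 inverts only C2' (to R) through its 4-methoxybenzylic cation, ring D being already the thermodynamic trans isomer and able only to return to itself, and C3, C3' and C10 do not ionise under these conditions.

**Step 23**
Reactants: 32 octamethyl ether
Product: 33 CNP0154047.3 (target), (2S,3S,10S,2'R,3'R)
Conditions: BBr3 (24 equiv), CH2Cl2, −78 °C → rt; MeOH then H2O, 0 °C
Reagents that add atoms: none
Why: BBr3 cleavage of the eight aryl methyl ethers, in a molecule that holds no alkene or suitably placed arene to intercept a C2 or C2' cation, so a furan opened by the Lewis acid should re-close to the same trans ring on protic work-up with no stereocentre altered.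

**Compound list**
1 | 3,5-dimethoxybenzyl alcohol | COc1cc(CO)cc(OC)c1 | starting material
2 | (2,6-dibromo-3,5-dimethoxyphenyl)methanol | COc1cc(OC)c(Br)c(CO)c1Br | intermediate
3 | [(2,6-dibromo-3,5-dimethoxyphenyl)methoxy]triisopropylsilane | COc1cc(OC)c(Br)c(CO[Si](C(C)C)(C(C)C)C(C)C)c1Br | intermediate
4 | 3,5-dimethoxybenzoyl chloride | COc1cc(cc(OC)c1)C(=O)Cl | starting material
5 | [3-bromo-4,6-dimethoxy-2-(triisopropylsilyloxymethyl)phenyl]lithium | COc1cc(OC)c(Br)c(CO[Si](C(C)C)(C(C)C)C(C)C)c1[Li] | intermediate
6 | [3-bromo-4,6-dimethoxy-2-(triisopropylsilyloxymethyl)phenyl](3,5-dimethoxyphenyl)methanone | COc1cc(OC)c(Br)c(CO[Si](C(C)C)(C(C)C)C(C)C)c1C(=O)c1cc(OC)cc(OC)c1 | intermediate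
7 | [3-bromo-6-hydroxy-4-methoxy-2-(triisopropylsilyloxymethyl)phenyl](3,5-dimethoxyphenyl)methanone | COc1cc(O)c(C(=O)c2cc(OC)cc(OC)c2)c(CO[Si](C(C)C)(C(C)C)C(C)C)c1Br | intermediate
8 | hydrazone of 7 (E/Z mixture) | COc1cc(O)c(C(=NN)c2cc(OC)cc(OC)c2)c(CO[Si](C(C)C)(C(C)C)C(C)C)c1Br | intermediate
9 | 4-methoxybenzyl chloride | COc1ccc(CCl)cc1 | starting material
10 | 4-methoxybenzyl ether of 8 (E/Z mixture) | COc1ccc(COc2cc(OC)c(Br)c(CO[Si](C(C)C)(C(C)C)C(C)C)c2C(=NN)c2cc(OC)cc(OC)c2)cc1 | intermediate
11 | diaryldiazomethane from 10 | COc1ccc(COc2cc(OC)c(Br)c(CO[Si](C(C)C)(C(C)C)C(C)C)c2C(=[N+]=[N-])c2cc(OC)cc(OC)c2)cc1 | intermediate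
12 | (2R,3S)-cis-dihydrobenzofuran | COc1ccc([C@@H]2Oc3cc(OC)c(Br)c(CO[Si](C(C)C)(C(C)C)C(C)C)c3[C@@H]2c2cc(OC)cc(OC)c2)cc1 | intermediate
13 | (2S,3S)-trans-dihydrobenzofuran | COc1ccc([C@H]2Oc3cc(OC)c(Br)c(CO[Si](C(C)C)(C(C)C)C(C)C)c3[C@@H]2c2cc(OC)cc(OC)c2)cc1 | intermediate
14 | ring-B aldehyde, (2S,3S) | COc1ccc([C@H]2Oc3cc(OC)c(Br)c(CO[Si](C(C)C)(C(C)C)C(C)C)c3[C@@H]2c2cc(OC)cc(OC)c2C=O)cc1 | intermediate
15 | ring-B benzylic alcohol, (2S,3S) | COc1ccc([C@H]2Oc3cc(OC)c(Br)c(CO[Si](C(C)C)(C(C)C)C(C)C)c3[C@@H]2c2cc(OC)cc(OC)c2CO)cc1 | intermediate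
16 | diol, (2S,3S) | COc1ccc([C@H]2Oc3cc(OC)c(Br)c(CO)c3[C@@H]2c2cc(OC)cc(OC)c2CO)cc1 | intermediate
17 | bis(bromomethyl) compound, (2S,3S) | COc1ccc([C@H]2Oc3cc(OC)c(Br)c(CBr)c3[C@@H]2c2cc(OC)cc(OC)c2CBr)cc1 | intermediate
18 | eight-membered cyclic sulfide, (2S,3S) | COc1ccc([C@H]2Oc3cc(OC)c(Br)c4c3[C@@H]2c2cc(OC)cc(OC)c2CSC4)cc1 | intermediate
19 | eight-membered cyclic sulfone, (2S,3S) (key-step precursor) | COc1ccc([C@H]2Oc3cc(OC)c(Br)c4c3[C@@H]2c2cc(OC)cc(OC)c2CS(=O)(=O)C4)cc1 | intermediate
20 | alpha-bromo sulfone (Br drawn on C11, epimer mixture) | COc1ccc([C@H]2Oc3cc(OC)c(Br)c4c3[C@@H]2c2cc(OC)cc(OC)c2CS(=O)(=O)C4Br)cc1 | intermediate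
21 | episulfone (thiirane 1,1-dioxide across C10 and C11, cis-fused) | COc1ccc([C@H]2Oc3cc(OC)c(Br)c4c3[C@@H]2c2cc(OC)cc(OC)c2C2C4S2(=O)=O)cc1 | intermediate
22 | bromo dibenzocycloheptene, (2S,3S) (key-step product) | COc1ccc([C@H]2Oc3cc(OC)c(Br)c4c3[C@@H]2c2cc(OC)cc(OC)c2C=C4)cc1 | intermediate
23 | 1,3-dimethoxybenzene | COc1cccc(OC)c1 | starting material
24 | C10-(2,4-dimethoxyphenyl) bromide, (2S,3S,10S) | COc1ccc([C@H]2Oc3cc(OC)c(Br)c4c3[C@@H]2c2cc(OC)cc(OC)c2[C@H](c2ccc(OC)cc2OC)C4)cc1 | intermediate
25 | aryllithium from 24 (Li on carbon d) | COc1ccc([C@H]2Oc3cc(OC)c([Li])c4c3[C@@H]2c2cc(OC)cc(OC)c2[C@H](c2ccc(OC)cc2OC)C4)cc1 | intermediate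
26 | carbon-d 3,5-dimethoxybenzoyl ketone, (2S,3S,10S) | COc1ccc([C@H]2Oc3cc(OC)c(C(=O)c5cc(OC)cc(OC)c5)c4c3[C@@H]2c2cc(OC)cc(OC)c2[C@H](c2ccc(OC)cc2OC)C4)cc1 | intermediate
27 | ortho-hydroxy ketone (OH on carbon c) | COc1ccc([C@H]2Oc3cc(O)c(C(=O)c5cc(OC)cc(OC)c5)c4c3[C@@H]2c2cc(OC)cc(OC)c2[C@H](c2ccc(OC)cc2OC)C4)cc1 | intermediate
28 | hydrazone of 27 (E/Z mixture) | COc1ccc([C@H]2Oc3cc(O)c(C(=NN)c5cc(OC)cc(OC)c5)c4c3[C@@H]2c2cc(OC)cc(OC)c2[C@H](c2ccc(OC)cc2OC)C4)cc1 | intermediate
29 | 4-methoxybenzyl ether of 28 | COc1ccc([C@H]2Oc3cc(OCc6ccc(OC)cc6)c(C(=NN)c5cc(OC)cc(OC)c5)c4c3[C@@H]2c2cc(OC)cc(OC)c2[C@H](c2ccc(OC)cc2OC)C4)cc1 | intermediate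
30 | diaryldiazomethane from 29 | COc1ccc([C@H]2Oc3cc(OCc6ccc(OC)cc6)c(C(=[N+]=[N-])c5cc(OC)cc(OC)c5)c4c3[C@@H]2c2cc(OC)cc(OC)c2[C@H](c2ccc(OC)cc2OC)C4)cc1 | intermediate
31 | octamethyl ether with cis ring E, (2S,3S,10S,2'S,3'R) | COc1ccc([C@H]2Oc3cc4c(c5c3[C@@H]2c2cc(OC)cc(OC)c2[C@H](c2ccc(OC)cc2OC)C5)[C@@H](c2cc(OC)cc(OC)c2)[C@@H](c2ccc(OC)cc2)O4)cc1 | intermediate
32 | octamethyl ether of the target, (2S,3S,10S,2'R,3'R) | COc1ccc([C@H]2Oc3cc4c(c5c3[C@@H]2c2cc(OC)cc(OC)c2[C@H](c2ccc(OC)cc2OC)C5)[C@@H](c2cc(OC)cc(OC)c2)[C@H](c2ccc(OC)cc2)O4)cc1 | intermediate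
33 | CNP0154047.3 | Oc1ccc([C@H]2Oc3cc4c(c5c3[C@@H]2c2cc(O)cc(O)c2[C@H](c2ccc(O)cc2O)C5)[C@@H](c2cc(O)cc(O)c2)[C@H](c2ccc(O)cc2)O4)cc1 | target

**Step count:** 23 steps in total. The longest linear sequence is 23 steps (1 to 33).

**Steps most likely to fail**

1. **Step 16 (hydroarylation).**
   - What may go wrong: the acid may also ionise the C2–O bond of ring D, which is a cyclic 4-methoxybenzyl aryl ether, and the excess arene may capture that cation irreversibly. Long exposure could also make the C10–aryl bond reversible and erode facial selectivity.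
   - Fallback: the C10 cation is generated from a leaving group in an ionising solvent instead of by protonating the alkene with a superacid.
   - Setting out from 22, oxymercuration (Hg(OAc)2, THF/H2O) should give the hydroxy organomercurial acetate F1. NaBH4/NaOH then removes mercury to give the C10 benzylic alcohol F2.
   - F2 is ionised in 1,1,1,3,3,3-hexafluoropropan-2-ol without added strong acid in the presence of 23 (dehydrative Friedel–Crafts benzylation). The approach is again from the convex face, and the route is rejoined at 24.

2. **Step 15 (ring contraction).**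
   - What may go wrong: repeated halogenation at the two activated benzylic positions, addition of difluorocarbene from spent CBr2F2 to the electron-rich alkene, or a slow 1,3-elimination in the crowded ring.
   - Fallback: the same C10=C11 bond is made reductively.
   - Setting out from diol 16, MnO2 (CH2Cl2, rt) should give the dialdehyde F3. Intramolecular McMurry coupling with low-valent titanium (TiCl4, Zn, pyridine, THF, reflux, high dilution), which aryl bromides tolerate, rejoins the route at 22.

3. **Step 21 (second carbene insertion).**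
   - What may go wrong: a mismatch between the catalyst and the resident stereocentres may lower facial selectivity, or carbene formation at the doubly ortho-substituted diazo carbon may be slow, with diversion to azine or ketone. Step 7 shares the steric problem but is run on simple material.
   - Fallback: ring E is built by one-carbon homologation and cation closure.
   - Setting out from ketone 26, Corey–Chaykovsky methylenation (Me3SI, NaH, DMSO/THF) should give the epoxide F4. ZnI2 (Meinwald rearrangement) gives the diarylacetaldehyde F5, and 4-methoxyphenylmagnesium bromide gives the carbinol F6.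
   - The C3' diastereomers of F6 are separable because the rest of the molecule is a single enantiomer.
   - BBr3 on the 3'R series cleaves all nine methyl ethers, and the freed phenol on carbon c closes ring E trans onto the benzylic cation. The route is rejoined at 33.

**Further compounds**
F1 | step 16 | C10-hydroxy C11-acetoxymercurio adduct of 22 | COc1ccc([C@H]2Oc3cc(OC)c(Br)c4c3[C@@H]2c2cc(OC)cc(OC)c2C(O)C4[Hg]OC(C)=O)cc1
F2 | step 16 | C10 benzylic alcohol (epimer mixture at C10) | COc1ccc([C@H]2Oc3cc(OC)c(Br)c4c3[C@@H]2c2cc(OC)cc(OC)c2C(O)C4)cc1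
F3 | step 15 | dialdehyde from 16, (2S,3S) | COc1ccc([C@H]2Oc3cc(OC)c(Br)c(C=O)c3[C@@H]2c2cc(OC)cc(OC)c2C=O)cc1
F4 | step 21 | 2,2-diaryloxirane from 26 (epimer mixture at the new carbon) | COc1ccc([C@H]2Oc3cc(OC)c(C5(CO5)c6cc(OC)cc(OC)c6)c4c3[C@@H]2c2cc(OC)cc(OC)c2[C@H](c2ccc(OC)cc2OC)C4)cc1
F5 | step 21 | diarylacetaldehyde (epimer mixture at C3') | COc1ccc([C@H]2Oc3cc(OC)c(C(C=O)c5cc(OC)cc(OC)c5)c4c3[C@@H]2c2cc(OC)cc(OC)c2[C@H](c2ccc(OC)cc2OC)C4)cc1
F6 | step 21 | 1,2,2-triarylethanol, 3'R series after separation (carbinol epimers) | COc1ccc([C@H]2Oc3cc(OC)c([C@@H](c5cc(OC)cc(OC)c5)C(O)c6ccc(OC)cc6)c4c3[C@@H]2c2cc(OC)cc(OC)c2[C@H](c2ccc(OC)cc2OC)C4)cc1
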